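## Retrosynthetic overview

1. The ten-membered ring is closed last by ring-closing metathesis at C3=C4 of triene 23; its 1,3-diene (C5=C16, C4) comes from ethylene enyne metathesis of the propargylic chloride 22.
2. The γ-lactone (C8–C17 bond), the C12 ketone, the C11 methyl centre and the C14 carbinol all come from one SmI2 operation on α-bromopropionate 18: Reformatsky closure, then reductive opening of a 7-oxanorbornanone with kinetic protonation at C11.
3. C6–Cl/C7–O and the alkyne come from a chloroallenylzinc addition to aldehyde 14; C2 comes from a chelate-controlled vinyl addition.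
4. The cyclohexane (C1, C10–C14) is made by the key exo Diels–Alder reaction of 2-methyl-3-silyloxyfuran 7 with enal 4, whose C9 centre (L-threonate, from vitamin C) controls the facial selectivity.
5. Ring order: oxygen-bridged cyclohexane (cycloaddition) → γ-lactone → ten-membered carbocycle.

Assumption: atoms of all intermediates carry briarane numbers (C1–C20); compounds 1 and 5 and all named reagents are taken as commercial.

## Route

Step 1
Reactants: 1 methyl 3,4-O-isopropylidene-L-threonate
Product: 2 methyl (2R)-2-[(4S)-2,2-dimethyl-1,3-dioxolan-4-yl]-2-(triethylsilyloxy)acetate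
Conditions: Et3SiCl, imidazole, DMAP (cat.), CH2Cl2, 0 → 23 °C
Reagents that add atoms: chlorotriethylsilane CC[Si](Cl)(CC)CC
Why: Imidazole-mediated silylation masks the future C9 hydroxyl; both bought stereocentres (C9 and the temporary C8 centre) are untouched.

Step 2
Reactants: 2 methyl (2R)-2-[(4S)-2,2-dimethyl-1,3-dioxolan-4-yl]-2-(triethylsilyloxy)acetate
Product: 4 (2E,4S)-4-[(4S)-2,2-dimethyl-1,3-dioxolan-4-yl]-2-methyl-4-(triethylsilyloxy)but-2-enal, via silyloxy aldehyde 3 (not isolated)
Conditions: i-Bu2AlH, CH2Cl2, −78 °C; then Ph3P=C(CH3)CHO, toluene, 80 °C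
Reagents that add atoms: 2-(triphenylphosphoranylidene)propanal CC(C=O)=P(c1ccccc1)(c1ccccc1)c1ccccc1
Why: DIBAL half-reduction gives the labile α-silyloxy aldehyde, which is olefinated crude in a Wittig reaction with the stabilised formyl ylide (E-selective), leaving C9 intact.

Step 3
Reactants: 5 3-hydroxybutan-2-one (acetoin)
Product: 6 2-methylfuran-3(2H)-one
Conditions: NaH (2.2 equiv), HCO2Et, Et2O, 0 → 23 °C; then aq. HCl
Reagents that add atoms: ethyl formate CCOC=O
Why: Claisen formylation of the methyl ketone followed by acid-catalysed cyclodehydration gives the furanone; its single centre is removed in the next step.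

Step 4
Reactants: 6 2-methylfuran-3(2H)-one
Product: 7 2-methyl-3-(triethylsilyloxy)furan
Conditions: Et3SiOTf, Et3N, Et2O, −78 → 0 °C
Reagents that add atoms: triethylsilyl trifluoromethanesulfonate CC[Si](CC)(CC)OS(=O)(=O)C(F)(F)F
Why: Soft enolisation and O-silylation aromatise the furanone to the electron-rich 3-silyloxyfuran diene.

Step 5
Reactants: 4 (2E,4S)-enal; 7 2-methyl-3-(triethylsilyloxy)furan
Product: 8 exo-formyl 7-oxanorbornene cycloadduct
Conditions: 7 (3 equiv), CH2Cl2, 1.3 GPa, 25 °C, 48 h; used at once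
Reagents that add atoms: none
Why: Normal-demand Diels–Alder cycloaddition in which the nucleophilic furan C2 (C11) bonds to the enal β-carbon C10; A1,3 strain with the C1 methyl holds C9–H in the alkene plane so the diene adds anti to the C9–OSi bond (sets C10 and C1), the α-methyl enal reacts through the exo-formyl transition state (methyl and C9 chain endo), and the oxygen bridge fixes C14 and C11.

Step 6
Reactants: 8 exo-formyl 7-oxanorbornene cycloadduct
Product: 9 (2S)-vinyl carbinol
Conditions: CH2=CHMgBr, MgBr2·OEt2, CH2Cl2/THF, −78 °C; aq. NH4Cl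
Reagents that add atoms: vinylmagnesium bromide C=C[Mg]Br
Why: Cram-chelate Grignard addition in which magnesium bridges the aldehyde oxygen and the neighbouring bridge oxygen, so vinyl attacks from the face next to the small C1 methyl (anti to C10) and gives the 2S carbinol.

Step 7
Reactants: 9 (2S)-vinyl carbinol
Product: 10 bridged ketone diol
Conditions: HF·pyridine, pyridine, THF, 0 °C
Reagents that add atoms: none
Why: Acidic fluoride desilylation cleaves the silyl enol ether by C13 protonation (no enolate, so the oxygen bridge is not eliminated) and the C9 silyl ether while the acetonide stays; the ketone can no longer undergo cycloreversion.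

Step 8
Reactants: 10 bridged ketone diol
Product: 11 2,9-diacetate
Conditions: Ac2O, DMAP (cat.), pyridine, CH2Cl2, 0 → 23 °C
Reagents that add atoms: acetic anhydride CC(=O)OC(C)=O
Why: DMAP-catalysed acylation installs both final acetates on the secondary alcohols at C2 and C9 without touching any stereocentre.

Step 9
Reactants: 11 2,9-diacetate
Product: 12 7,8-diol
Conditions: AcOH/H2O (4:1), 40 °C
Reagents that add atoms: none
Why: Acid-catalysed acetal hydrolysis frees the C7/C8 diol; the acetates, the bridged ketone and the allylic ester tolerate aqueous acetic acid.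

Step 10
Reactants: 12 7,8-diol
Product: 13 7,8-bis(triethylsilyl) ether
Conditions: Et3SiOTf, 2,6-lutidine, CH2Cl2, −78 °C
Reagents that add atoms: triethylsilyl trifluoromethanesulfonate CC[Si](CC)(CC)OS(=O)(=O)C(F)(F)F
Why: Silyl triflate silylation caps both hydroxyls at low temperature before the C9 acetate can migrate to O8.

Step 11
Reactants: 13 7,8-bis(triethylsilyl) ether
Product: 14 C7 aldehyde
Conditions: (COCl)2, DMSO, CH2Cl2, −78 → −35 °C; then Et3N, −78 °C
Reagents that add atoms: none
Why: Swern oxidation, under which the primary triethylsilyl ether is cleaved and oxidised selectively while the secondary one survives; the cold base does not epimerise C8 or eliminate the β-acetate.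

Step 12
Reactants: 14 C7 aldehyde
Product: 15 anti-chlorohydrin
Conditions: Me3SiC≡CCH2Cl, n-BuLi, ZnBr2, THF, −90 → −78 °C; then 14, −78 °C; aq. NH4Cl
Reagents that add atoms: 3-chloro-1-(trimethylsilyl)prop-1-yne ClCC#C[Si](C)(C)C
Why: Chloroallenylzinc addition (SE2' through a cyclic transition state) gives the anti chlorohydrin, which sets C6 relative to C7, and polar Felkin–Anh control by the non-chelating C8 silyloxy group sets C7 anti to C8; the organozinc ignores the esters and the hindered ketone.

Step 13
Reactants: 15 anti-chlorohydrin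
Product: 16 C7 2-bromopropanoate
Conditions: CH3CHBrCOBr, pyridine, CH2Cl2, −20 °C
Reagents that add atoms: 2-bromopropanoyl bromide CC(Br)C(Br)=O
Why: Acid bromide acylation of the only free alcohol; the CHBr centre is an inconsequential epimer mixture because it becomes an enolate.

Step 14
Reactants: 16 C7 2-bromopropanoate
Product: 17 C8 alcohol
Conditions: HF·pyridine, pyridine, THF, 0 → 23 °C
Reagents that add atoms: none
Why: Fluoride desilylation of the secondary silyl ether under acidic conditions that leave the alkynylsilane, the α-bromo ester and the acetates alone.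

Step 15
Reactants: 17 C8 alcohol
Product: 18 C8 ketone
Conditions: Dess–Martin periodinane, NaHCO3, CH2Cl2, 0 → 23 °C
Reagents that add atoms: none
Why: Dess–Martin oxidation under buffered, non-basic conditions gives the ketone without epimerising the α-acyloxy centres C7 and C9; the temporary C8 centre is erased after it has set C7.

Step 16
Reactants: 18 C8 ketone
Product: 20 14-hydroxy-12-oxo γ-lactone, via bridged hydroxy lactone 19 (not isolated)
Conditions: SmI2 (2.2 equiv), THF, −78 °C; then MeOH, SmI2 (2.5 equiv), −78 °C; AcOH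
Reagents that add atoms: none
Why: Samarium Reformatsky reaction (the samarium enolate adds to the C8 ketone with the C9 chain trans to C6 and the methyl trans to C9 on the new five-membered ring, setting C8 and C17) followed by reductive cleavage of the α-alkoxy ketone C11–O bond, after which methanol protonates the C11=C12 enolate anti to the pseudo-axial C10 side chain to give the 11R ketone and the free C14 alcohol.

Step 17
Reactants: 20 14-hydroxy-12-oxo γ-lactone
Product: 21 C14 butanoate
Conditions: (n-PrCO)2O, DMAP (cat.), pyridine, CH2Cl2, 0 °C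
Reagents that add atoms: butanoic anhydride CCCC(=O)OC(=O)CCC
Why: DMAP-catalysed acylation of the secondary C14 alcohol; the tertiary C8 alcohol does not react at 0 °C.

Step 18
Reactants: 21 C14 butanoate
Product: 22 terminal alkyne
Conditions: Bu4NF, AcOH (1:1.2), THF, 0 °C
Reagents that add atoms: none
Why: Buffered fluoride protodesilylation of the alkynylsilane; acetic acid keeps the medium non-basic so the β-acyloxy ketone does not eliminate.

Step 19
Reactants: 22 terminal alkyne
Product: 23 triene
Conditions: second-generation Grubbs catalyst RuCl2(=CHPh)(PCy3)(H2IMes) (10 mol %), ethylene (1 atm), CH2Cl2, 40 °C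
Reagents that add atoms: ethylene C=C
Why: Cross enyne metathesis with ethylene turns the alkyne into the 2-substituted buta-1,3-diene (C5=C16 methylene and a C4 vinyl) without touching a stereocentre.

Step 20
Reactants: 23 triene
Product: 24 ptilosarcone
Conditions: second-generation Hoveyda–Grubbs catalyst RuCl2(=CH-C6H4-2-O-i-Pr)(H2IMes) (15 mol %), toluene (0.5 mM), 80 °C, argon sparge
Reagents that add atoms: none
Why: Ring-closing metathesis between the C2 vinyl group and the monosubstituted end of the diene at high dilution closes the ten-membered ring, with ring strain giving the Z C3=C4 olefin and the 1,1-disubstituted C5=C16 alkene staying out.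

## Compound list

1 | methyl 3,4-O-isopropylidene-L-threonate = methyl (2R)-2-[(4S)-2,2-dimethyl-1,3-dioxolan-4-yl]-2-hydroxyacetate | COC(=O)[C@H](O)[C@@H]1COC(C)(C)O1 | starting material
2 | methyl (2R)-2-[(4S)-2,2-dimethyl-1,3-dioxolan-4-yl]-2-(triethylsilyloxy)acetate | COC(=O)[C@H](O[Si](CC)(CC)CC)[C@@H]1COC(C)(C)O1 | intermediate
3 | (2R)-2-[(4S)-2,2-dimethyl-1,3-dioxolan-4-yl]-2-(triethylsilyloxy)acetaldehyde | O=C[C@H](O[Si](CC)(CC)CC)[C@@H]1COC(C)(C)O1 | intermediate
4 | (2E,4S)-4-[(4S)-2,2-dimethyl-1,3-dioxolan-4-yl]-2-methyl-4-(triethylsilyloxy)but-2-enal | O=C/C(C)=C/[C@H](O[Si](CC)(CC)CC)[C@@H]1COC(C)(C)O1 | intermediate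
5 | 3-hydroxybutan-2-one (acetoin, racemic) | CC(O)C(C)=O | starting material
6 | 2-methylfuran-3(2H)-one (racemic) | CC1OC=CC1=O | intermediate
7 | 2-methyl-3-(triethylsilyloxy)furan | Cc1occc1O[Si](CC)(CC)CC | intermediate
8 | cycloadduct: 7-oxabicyclo[2.2.1]hept-5-ene with the oxygen bridge between C11 and C14; C1 bears CH3 (endo) and CHO (exo), C10 bears the endo (S)-CH(OSiEt3)[(S)-2,2-dimethyl-1,3-dioxolan-4-yl] chain, C11 bears CH3, C12 bears OSiEt3 (C12=C13) | O=C[C@]1(C)[C@H]([C@]2(C)O[C@H]1C=C2O[Si](CC)(CC)CC)[C@H](O[Si](CC)(CC)CC)[C@@H]3COC(C)(C)O3 | intermediate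
9 | (2S)-vinyl carbinol of 8 (C2 bears OH and CH=CH2) | C=C[C@H](O)[C@]1(C)[C@H]([C@]2(C)O[C@H]1C=C2O[Si](CC)(CC)CC)[C@H](O[Si](CC)(CC)CC)[C@@H]3COC(C)(C)O3 | intermediate
10 | bridged ketone diol (7-oxanorbornan-2-one: C12 ketone; free OH at C2 and C9; C7/C8 acetonide) | C=C[C@H](O)[C@]1(C)[C@H]([C@]2(C)O[C@H]1CC2=O)[C@H](O)[C@@H]3COC(C)(C)O3 | intermediate
11 | 2,9-diacetate of 10 | C=C[C@H](OC(C)=O)[C@]1(C)[C@H]([C@]2(C)O[C@H]1CC2=O)[C@H](OC(C)=O)[C@@H]3COC(C)(C)O3 | intermediate
12 | 7,8-diol (acetonide of 11 removed) | C=C[C@H](OC(C)=O)[C@]1(C)[C@H]([C@]2(C)O[C@H]1CC2=O)[C@H](OC(C)=O)[C@@H](O)CO | intermediate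
13 | 7,8-bis(triethylsilyl) ether of 12 | C=C[C@H](OC(C)=O)[C@]1(C)[C@H]([C@]2(C)O[C@H]1CC2=O)[C@H](OC(C)=O)[C@@H](O[Si](CC)(CC)CC)CO[Si](CC)(CC)CC | intermediate
14 | C7 aldehyde with C8 triethylsilyl ether | C=C[C@H](OC(C)=O)[C@]1(C)[C@H]([C@]2(C)O[C@H]1CC2=O)[C@H](OC(C)=O)[C@@H](O[Si](CC)(CC)CC)C=O | intermediate
15 | anti-chlorohydrin (C7-OH, C6-Cl, C5≡C4-SiMe3; C7 anti to C8-OSiEt3) | C=C[C@H](OC(C)=O)[C@]1(C)[C@H]([C@]2(C)O[C@H]1CC2=O)[C@H](OC(C)=O)[C@@H](O[Si](CC)(CC)CC)[C@@H](O)[C@@H](Cl)C#C[Si](C)(C)C | intermediate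
16 | C7 2-bromopropanoate of 15 (CHBr epimers) | C=C[C@H](OC(C)=O)[C@]1(C)[C@H]([C@]2(C)O[C@H]1CC2=O)[C@H](OC(C)=O)[C@@H](O[Si](CC)(CC)CC)[C@@H](OC(=O)C(C)Br)[C@@H](Cl)C#C[Si](C)(C)C | intermediate
17 | C8 alcohol (silyl ether of 16 removed) | C=C[C@H](OC(C)=O)[C@]1(C)[C@H]([C@]2(C)O[C@H]1CC2=O)[C@H](OC(C)=O)[C@@H](O)[C@@H](OC(=O)C(C)Br)[C@@H](Cl)C#C[Si](C)(C)C | intermediate
18 | C8 ketone | C=C[C@H](OC(C)=O)[C@]1(C)[C@H]([C@]2(C)O[C@H]1CC2=O)[C@H](OC(C)=O)C(=O)[C@@H](OC(=O)C(C)Br)[C@@H](Cl)C#C[Si](C)(C)C | intermediate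
19 | bridged hydroxy lactone (γ-lactone closed, C8-OH; oxygen bridge and C12 ketone still in place) | C=C[C@H](OC(C)=O)[C@]1(C)[C@H]([C@]2(C)O[C@H]1CC2=O)[C@H](OC(C)=O)[C@]3(O)[C@@H](C)C(=O)O[C@H]3[C@@H](Cl)C#C[Si](C)(C)C | intermediate
20 | 14-hydroxy-12-oxo γ-lactone (bridge opened; 11R methyl; free OH at C14 and C8) | C=C[C@H](OC(C)=O)[C@]1(C)[C@H]([C@@H](C)C(=O)C[C@@H]1O)[C@H](OC(C)=O)[C@]3(O)[C@@H](C)C(=O)O[C@H]3[C@@H](Cl)C#C[Si](C)(C)C | intermediate
21 | C14 butanoate of 20 | C=C[C@H](OC(C)=O)[C@]1(C)[C@H]([C@@H](C)C(=O)C[C@@H]1OC(=O)CCC)[C@H](OC(C)=O)[C@]3(O)[C@@H](C)C(=O)O[C@H]3[C@@H](Cl)C#C[Si](C)(C)C | intermediate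
22 | terminal alkyne (SiMe3 of 21 removed) | C=C[C@H](OC(C)=O)[C@]1(C)[C@H]([C@@H](C)C(=O)C[C@@H]1OC(=O)CCC)[C@H](OC(C)=O)[C@]3(O)[C@@H](C)C(=O)O[C@H]3[C@@H](Cl)C#C | intermediate
23 | triene (C2 vinyl; C6 bears the buta-1,3-dien-2-yl group C5(=C16H2)–C4H=CH2) | C=C[C@H](OC(C)=O)[C@]1(C)[C@H]([C@@H](C)C(=O)C[C@@H]1OC(=O)CCC)[C@H](OC(C)=O)[C@]3(O)[C@@H](C)C(=O)O[C@H]3[C@@H](Cl)C(=C)C=C | intermediate
24 | ptilosarcone | C=C1/C=C\[C@H](OC(C)=O)[C@]2(C)[C@H]([C@@H](C)C(=O)C[C@@H]2OC(=O)CCC)[C@H](OC(C)=O)[C@]2(O)[C@@H](C)C(=O)O[C@H]2[C@H]1Cl | target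

## Step count and weak points

Total step count: 20. Longest linear sequence: 18 steps (1 → 24 through steps 1, 2 and 5–20).

The three steps most likely to fail:

Step 5, the furan Diels–Alder reaction. The exo-formyl mode is assumed from the behaviour of α-methyl enals with bridged dienes and has not been shown for this pair, and the trisubstituted enal may react slowly or reversibly. The fallback sets out from 4 (with 7) and replaces the concerted cycloaddition by a stepwise polar annulation. BF3·OEt2 at −78 °C promotes Mukaiyama–Michael addition of 7 through C11 to the enal (again anti to the C9–OSi bond) and gives, after aqueous work-up, the 2,2-disubstituted furan-3(2H)-one aldehyde F1. Pyrrolidinium acetate then forms the enamine of the α-branched aldehyde, which adds intramolecularly to the furanone C14 and closes the C1–C14 bond to give the 7-oxanorbornanone aldehyde F2. Vinylmagnesium bromide at −78 °C adds to the chelated exo aldehyde faster than to the ketone to give the vinyl carbinol F3, and HF·pyridine removes the silyl ether to come back to the route at 10.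

Step 16, the samarium cascade. Two electron-transfer events must run in the presence of a propargylic chloride and two α-acyloxy groups on the C8 ketone. The fallback sets out from 18, gives up the one-flask cascade and the samarium enolate, and closes the lactone first by a zinc Reformatsky reaction (activated Zn, THF, 0 °C). Zinc does not reduce the bridged ketone, the α-acyloxy groups or the chloride, so 19 is isolated. The bridge is then opened on this simpler substrate in a single SmI2/MeOH event at −78 °C, which comes back to the route at 20; no new compound F0.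

Step 20, the ring-closing metathesis. Ten-membered carbocycles form reluctantly, and dimerisation or the E olefin may compete. The fallback sets out from 22 and skips the triene: ring-closing enyne metathesis with the second-generation Grubbs catalyst at high dilution without ethylene. The ruthenium alkylidene is loaded on the C2 vinyl group and adds to the alkyne in the endo mode, so ring and diene form in one event and the route is rejoined at 24; no new compound F0.

## Further compounds

F1 | step 5 | Mukaiyama–Michael adduct: 2-methyl-2-substituted furan-3(2H)-one with a CH(CH3)CHO group at C10 (C1 epimers) | O=CC(C)[C@H]([C@]2(C)OC=CC2=O)[C@H](O[Si](CC)(CC)CC)[C@@H]3COC(C)(C)O3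
F2 | step 5 | 7-oxanorbornanone aldehyde (C12 ketone, exo CHO at C1, C9 silyl ether) | O=C[C@]1(C)[C@H]([C@]2(C)O[C@H]1CC2=O)[C@H](O[Si](CC)(CC)CC)[C@@H]3COC(C)(C)O3
F3 | step 5 | (2S)-vinyl carbinol of F2 | C=C[C@H](O)[C@]1(C)[C@H]([C@]2(C)O[C@H]1CC2=O)[C@H](O[Si](CC)(CC)CC)[C@@H]3COC(C)(C)O3
F0 | step 16 | none | none
F0 | step 20 | none | none
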